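The pitfall put first to the meeting was that flat columns invite averaging, and an average of one run belongs to that run's charge.

| setting | summer | dusk | flask |
|---|---|---|---|
| substrate | 0.30 M | 0.15 M | 0.30 M |
| remark | the very flask that is asked about, followed so far | run made earlier |  |
| time |  |  | 3.0 h |

- summer (time / min: ring / %, open dimer / %): 10.0: 38, 33; 25.0: 39, 30; 50.0: 36, 33; 80.0: 42, 32
- dusk (time / h: ring / %, open dimer / %): 0.250: 57, 30; 0.500: 52, 28; 1.33: 55, 31; 3.00: 55, 28

(each reading ± 2 percentage points)

- percent here means substrate units held: one open dimer counts as two
- percent here means substrate units held: one open trimer counts as three
- what may be going on: substrate -> ring; 2 substrate -> open dimer; substrate + open dimer -> open trimer; ring -> over-reaction product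

- how much ring there is at 3.0 h, in percent of the substrate charged
- how much open dimer there is at 3.0 h, in percent of the substrate charged
- amount of ring if the flask were left three thousand times as long, in percent of the substrate charged

The kineticist noted that both runs stand level within their scatter from their first readings, yet ring differs between the charges. She argued that in the proposed scheme ring takes one substrate, whereas the steps to open dimer and open trimer each join two partners. So the ratio of ring to the rest, a selectivity factor, should go roughly inversely with charge.

She therefore defined the dilution constant as charge times ring over what is not ring. The dusk run, with ring averaging 54.8 %, reads 0.181 M, and she proposed to carry this dilution constant. The summer run, averaging 38.7 %, reads 0.190 M. Turned round, the dusk value gave her own reckoning for ring at 0.30 M: 37.6 %.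

The forecaster, working from the summer averages, reported 38.5 % ring and 32 % open dimer at 3.0 h, and 10 % ring for the long wait, within 0 % to 41 %. He observed that “the more dilute run favours ring, the first-order path”.

The flask gives 37.7 % ring, 32.4 % open dimer, and 0 % ring after the long wait, below the forecast.

    substrate → ring (k = 1.40 min⁻¹)
    2 substrate → open dimer (k = 7.80 M⁻¹ min⁻¹)
    substrate + open dimer → open trimer (k = 8.30 M⁻¹ min⁻¹)
    ring → over-reaction product (k = 1.10 × 10⁻⁴ min⁻¹)

Its ring gives a dilution constant of 0.182 M. Removing the step from substrate + open dimer to open trimer would raise open dimer in this flask from 32.4 % to 56.1 %. In the neighbour charged with 0.75 M, the dusk constant reckons ring at 19.4 %, and that neighbour holds 20.3 % ring beside 45.5 % open trimer.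

(The data were computed with constants of no real substance; noise was put on by code.)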